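## Retrosynthetic overview

1. Target 29 comes from hexabenzyl ether 27: its 1,2,4-tris(benzyloxy)naphthalene ring is a masked 2-hydroxy-1,4-quinone, released by hydrogenolysis and air oxidation in the last step.
2. The pyranone ring comes from thermolysis of keto-dioxinone 25, itself made by a vinylogous aldol of arylacetaldehyde 20 with silyl dienolate 23.
3. Key disconnection: the central benzenoid ring is made by intermolecular Michael addition of lithiated toluate 5 to aryl enone 13, Dieckmann closure in the same flask, then dehydrogenation (steps 9 and 10).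
4. Toluate 5 comes from methyl orsellinate 1 (para-oxidation, reductive benzylation); enone 13 comes from aldehyde 7 and alkyne 9.
5. Ring order: both outer benzene rings are bought; the central carbocycle is formed first (steps 9 and 10), then the pyranone (step 17), then the quinone oxidation level (step 18).

Assumption: the target has no stereogenic element (it is achiral), so no enantiocontrol is needed; stereocentres in intermediates are racemic and are all erased before the end.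

## Route

Step 1
Reactants: 1 methyl 2,4-dihydroxy-6-methylbenzoate
Product: 2 methyl 4-(benzyloxy)-2-hydroxy-6-methylbenzoate
Conditions: BnBr (1.05 equiv), K2CO3 (1.1 equiv), acetone, reflux
Reagents that add atoms: benzyl bromide, BrCc1ccccc1
Why: Williamson etherification in which the 2-OH, hydrogen-bonded to the ester carbonyl, stays untouched so only the 4-OH is benzylated.

Step 2
Reactants: 2 methyl 4-(benzyloxy)-2-hydroxy-6-methylbenzoate
Product: 3 methyl 4-(benzyloxy)-2-methyl-3,6-dioxocyclohexa-1,4-diene-1-carboxylate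
Conditions: (KO3S)2NO (2.5 equiv), KH2PO4, H2O/acetone, rt
Reagents that add atoms: potassium nitrosodisulfonate, [K+].[K+].[O]N(S(=O)(=O)[O-])S(=O)(=O)[O-]
Why: Teuber oxidation of the single free phenol at its only open para position gives the p-quinone and fixes the third ring oxygen without regiochemical ambiguity.

Step 3
Reactants: 3 methyl 4-(benzyloxy)-2-methyl-3,6-dioxocyclohexa-1,4-diene-1-carboxylate
Product: 5 methyl 3,4,6-tris(benzyloxy)-2-methylbenzoate, via hydroquinone 4 (not isolated)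
Conditions: Na2S2O4, EtOAc/H2O, rt; then BnBr (2.5 equiv), K2CO3 (3 equiv), DMF, 60 °C, under Ar
Reagents that add atoms: benzyl bromide, BrCc1ccccc1
Why: dithionite reduction of the quinone followed by double Williamson benzylation of the air-sensitive hydroquinone under argon gives the fully protected toluate.

Step 4
Reactants: 6 2,4-dihydroxy-6-methylbenzaldehyde
Product: 7 2,4-bis(benzyloxy)-6-methylbenzaldehyde
Conditions: BnBr (2.4 equiv), K2CO3 (3 equiv), DMF, 60 °C
Reagents that add atoms: benzyl bromide, BrCc1ccccc1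
Why: Williamson etherification of both phenols, the chelated 2-OH reacting at 60 °C in DMF.

Step 5
Reactants: 8 but-3-yn-1-ol
Product: 9 tert-butyl(but-3-yn-1-yloxy)dimethylsilane
Conditions: TBSCl, imidazole, CH2Cl2, 0 °C to rt
Reagents that add atoms: tert-butyldimethylsilyl chloride, CC(C)(C)[Si](C)(C)Cl
Why: standard imidazole-mediated silylation of a primary alcohol.

Step 6
Reactants: 9 tert-butyl(but-3-yn-1-yloxy)dimethylsilane; 7 2,4-bis(benzyloxy)-6-methylbenzaldehyde
Product: 11 rac-1-[2,4-bis(benzyloxy)-6-methylphenyl]-5-(tert-butyldimethylsilyloxy)pent-2-yn-1-ol, via lithium acetylide 10 (not isolated)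
Conditions: n-BuLi, THF, −78 °C; then 7, −78 °C to 0 °C; then H2O
Reagents that add atoms: none
Why: 1,2-addition of a lithium acetylide to the aldehyde; the carbinol centre is racemic and is removed by oxidation in step 8.

Step 7
Reactants: 11 rac-1-[2,4-bis(benzyloxy)-6-methylphenyl]-5-(tert-butyldimethylsilyloxy)pent-2-yn-1-ol
Product: 12 rac-(E)-1-[2,4-bis(benzyloxy)-6-methylphenyl]-5-(tert-butyldimethylsilyloxy)pent-2-en-1-ol
Conditions: NaAlH2(OCH2CH2OMe)2, THF, 0 °C to rt; then aq. NaOH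
Reagents that add atoms: none
Why: hydroxyl-directed trans-hydroalumination of the propargylic alcohol followed by protonolysis gives the E-alkene only.

Step 8
Reactants: 12 rac-(E)-1-[2,4-bis(benzyloxy)-6-methylphenyl]-5-(tert-butyldimethylsilyloxy)pent-2-en-1-ol
Product: 13 (E)-1-[2,4-bis(benzyloxy)-6-methylphenyl]-5-(tert-butyldimethylsilyloxy)pent-2-en-1-one
Conditions: MnO2 (excess), CH2Cl2, rt
Reagents that add atoms: none
Why: neutral MnO2 oxidation of an alcohol that is both allylic and benzylic, without acid that could ionise the electron-rich carbinol or isomerise the alkene.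

Step 9
Reactants: 5 methyl 3,4,6-tris(benzyloxy)-2-methylbenzoate; 13 (E)-1-[2,4-bis(benzyloxy)-6-methylphenyl]-5-(tert-butyldimethylsilyloxy)pent-2-en-1-one
Product: 16 rac-2-[2,4-bis(benzyloxy)-6-methylbenzoyl]-5,6,8-tris(benzyloxy)-3-[2-(tert-butyldimethylsilyloxy)ethyl]-3,4-dihydronaphthalen-1(2H)-one, via lithiated toluate 14 (not isolated), via Michael adduct enolate 15 (not isolated)
Conditions: LiN(iPr)2 (1.1 equiv, commercial solution), THF, −78 °C; then 13, −78 °C to rt; then AcOH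
Reagents that add atoms: none
Why: intermolecular Michael addition of the benzylic toluate anion to the enone, whose di-ortho-substituted aryl ketone blocks 1,2-attack, then Dieckmann closure of the enolate onto the ester (Staunton–Weinreb annulation); the two new stereocentres are racemic and are erased in step 10.

Step 10
Reactants: 16 rac-2-[2,4-bis(benzyloxy)-6-methylbenzoyl]-5,6,8-tris(benzyloxy)-3-[2-(tert-butyldimethylsilyloxy)ethyl]-3,4-dihydronaphthalen-1(2H)-one
Product: 17 [2,4-bis(benzyloxy)-6-methylphenyl]{5,6,8-tris(benzyloxy)-3-[2-(tert-butyldimethylsilyloxy)ethyl]-1-hydroxynaphthalen-2-yl}methanone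
Conditions: DDQ (1.1 equiv), toluene, rt to 50 °C
Reagents that add atoms: none
Why: DDQ dehydrogenation by hydride abstraction from the benzylic C4–H, which is activated by the ortho and para benzyloxy groups, followed by tautomerisation to the hydrogen-bonded 2-aroyl-1-naphthol.

Step 11
Reactants: 17 [2,4-bis(benzyloxy)-6-methylphenyl]{5,6,8-tris(benzyloxy)-3-[2-(tert-butyldimethylsilyloxy)ethyl]-1-hydroxynaphthalen-2-yl}methanone
Product: 18 [2,4-bis(benzyloxy)-6-methylphenyl]{1,5,6,8-tetrakis(benzyloxy)-3-[2-(tert-butyldimethylsilyloxy)ethyl]naphthalen-2-yl}methanone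
Conditions: BnBr, Cs2CO3, DMF, 50 °C
Reagents that add atoms: benzyl bromide, BrCc1ccccc1
Why: Williamson etherification with the cesium naphtholate, reactive enough to overcome the chelated, hindered peri-hydroxyl, so that no free phenol is present in the oxidation and Lewis acid steps.

Step 12
Reactants: 18 [2,4-bis(benzyloxy)-6-methylphenyl]{1,5,6,8-tetrakis(benzyloxy)-3-[2-(tert-butyldimethylsilyloxy)ethyl]naphthalen-2-yl}methanone
Product: 19 [2,4-bis(benzyloxy)-6-methylphenyl][1,5,6,8-tetrakis(benzyloxy)-3-(2-hydroxyethyl)naphthalen-2-yl]methanone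
Conditions: HF·pyridine, pyridine/THF, 0 °C to rt
Reagents that add atoms: none
Why: fluoride-driven cleavage of the primary silyl ether under buffered conditions that leave benzyl ethers and the ketone untouched.

Step 13
Reactants: 19 [2,4-bis(benzyloxy)-6-methylphenyl][1,5,6,8-tetrakis(benzyloxy)-3-(2-hydroxyethyl)naphthalen-2-yl]methanone
Product: 20 2-{3-[2,4-bis(benzyloxy)-6-methylbenzoyl]-4,5,7,8-tetrakis(benzyloxy)naphthalen-2-yl}acetaldehyde
Conditions: Dess–Martin periodinane, CH2Cl2, 0 °C to rt; used at once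
Reagents that add atoms: none
Why: Dess–Martin oxidation stops cleanly at the enolisable arylacetaldehyde, which is carried forward without storage.

Step 14
Reactants: 21 2,2,6-trimethyl-4H-1,3-dioxin-4-one
Product: 23 [(2,2-dimethyl-6-methylidene-6H-1,3-dioxin-4-yl)oxy]trimethylsilane, via lithium dienolate 22 (not isolated)
Conditions: LiN(iPr)2 (commercial solution), THF, −78 °C; then TMSCl
Reagents that add atoms: chlorotrimethylsilane, C[Si](C)(C)Cl
Why: kinetic gamma-deprotonation of the vinylogous ester and O-silylation give the silyl dienol ether.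

Step 15
Reactants: 20 2-{3-[2,4-bis(benzyloxy)-6-methylbenzoyl]-4,5,7,8-tetrakis(benzyloxy)naphthalen-2-yl}acetaldehyde; 23 [(2,2-dimethyl-6-methylidene-6H-1,3-dioxin-4-yl)oxy]trimethylsilane
Product: 24 rac-6-(3-{3-[2,4-bis(benzyloxy)-6-methylbenzoyl]-4,5,7,8-tetrakis(benzyloxy)naphthalen-2-yl}-2-hydroxypropyl)-2,2-dimethyl-4H-1,3-dioxin-4-one
Conditions: BF3·OEt2 (1.0 equiv), CH2Cl2, −78 °C; then H2O
Reagents that add atoms: none
Why: vinylogous Mukaiyama aldol in which the dienol ether attacks the Lewis-acid-activated aldehyde through its terminal carbon at −78 °C, without base that would enolise the aldehyde; the new carbinol is racemic and is oxidised in step 16.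

Step 16
Reactants: 24 rac-6-(3-{3-[2,4-bis(benzyloxy)-6-methylbenzoyl]-4,5,7,8-tetrakis(benzyloxy)naphthalen-2-yl}-2-hydroxypropyl)-2,2-dimethyl-4H-1,3-dioxin-4-one
Product: 25 6-(3-{3-[2,4-bis(benzyloxy)-6-methylbenzoyl]-4,5,7,8-tetrakis(benzyloxy)naphthalen-2-yl}-2-oxopropyl)-2,2-dimethyl-4H-1,3-dioxin-4-one
Conditions: Dess–Martin periodinane, CH2Cl2, rt
Reagents that add atoms: none
Why: Dess–Martin oxidation of the secondary alcohol gives the keto-dioxinone under non-basic conditions that avoid aldol chemistry at the hindered diaryl ketone.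

Step 17
Reactants: 25 6-(3-{3-[2,4-bis(benzyloxy)-6-methylbenzoyl]-4,5,7,8-tetrakis(benzyloxy)naphthalen-2-yl}-2-oxopropyl)-2,2-dimethyl-4H-1,3-dioxin-4-one
Product: 27 6-({3-[2,4-bis(benzyloxy)-6-methylbenzoyl]-4,5,7,8-tetrakis(benzyloxy)naphthalen-2-yl}methyl)-4-hydroxy-2H-pyran-2-one, via acylketene 26 (not isolated)
Conditions: toluene, 110 °C
Reagents that add atoms: none
Why: thermal retro-[4+2] loss of acetone gives an acylketene that is trapped by the enol oxygen of the side-chain ketone in a six-membered lactonisation to the 4-hydroxy-2-pyranone.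

Step 18
Reactants: 27 6-({3-[2,4-bis(benzyloxy)-6-methylbenzoyl]-4,5,7,8-tetrakis(benzyloxy)naphthalen-2-yl}methyl)-4-hydroxy-2H-pyran-2-one
Product: 29 6-(2,4-dihydroxy-6-methylbenzoyl)-2,5-dihydroxy-7-[(4-hydroxy-2-oxo-2H-pyran-6-yl)methyl]naphthalene-1,4-dione, via tetrahydroxynaphthalene 28 (not isolated)
Conditions: H2 (1 atm), Pd/C, EtOAc/MeOH, rt; filter; then air, rt
Reagents that add atoms: none
Why: hydrogenolysis of all six aryl benzyl ethers (the tetra-ortho-substituted diaryl ketone resists reduction) gives a 1,2,4-trihydroxynaphthalene unit that autoxidises in air to the 2-hydroxy-1,4-quinone, whose oxygen positions were fixed in steps 2 and 9.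

## Compound list

1 | methyl 2,4-dihydroxy-6-methylbenzoate (methyl orsellinate) | COC(=O)c1c(C)cc(O)cc1O | starting material
2 | methyl 4-(benzyloxy)-2-hydroxy-6-methylbenzoate | COC(=O)c1c(C)cc(OCc2ccccc2)cc1O | intermediate
3 | methyl 4-(benzyloxy)-2-methyl-3,6-dioxocyclohexa-1,4-diene-1-carboxylate | COC(=O)C1=C(C)C(=O)C(OCc2ccccc2)=CC1=O | intermediate
4 | methyl 4-(benzyloxy)-3,6-dihydroxy-2-methylbenzoate (hydroquinone) | COC(=O)c1c(C)c(O)c(OCc2ccccc2)cc1O | intermediate
5 | methyl 3,4,6-tris(benzyloxy)-2-methylbenzoate | COC(=O)c1c(C)c(OCc2ccccc2)c(OCc2ccccc2)cc1OCc1ccccc1 | intermediate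
6 | 2,4-dihydroxy-6-methylbenzaldehyde | Cc1cc(O)cc(O)c1C=O | starting material
7 | 2,4-bis(benzyloxy)-6-methylbenzaldehyde | Cc1cc(OCc2ccccc2)cc(OCc2ccccc2)c1C=O | intermediate
8 | but-3-yn-1-ol | C#CCCO | starting material
9 | tert-butyl(but-3-yn-1-yloxy)dimethylsilane | C#CCCO[Si](C)(C)C(C)(C)C | intermediate
10 | [4-(tert-butyldimethylsilyloxy)but-1-yn-1-yl]lithium (lithium acetylide) | [Li]C#CCCO[Si](C)(C)C(C)(C)C | intermediate
11 | rac-1-[2,4-bis(benzyloxy)-6-methylphenyl]-5-(tert-butyldimethylsilyloxy)pent-2-yn-1-ol | Cc1cc(OCc2ccccc2)cc(OCc2ccccc2)c1C(O)C#CCCO[Si](C)(C)C(C)(C)C | intermediate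
12 | rac-(E)-1-[2,4-bis(benzyloxy)-6-methylphenyl]-5-(tert-butyldimethylsilyloxy)pent-2-en-1-ol | Cc1cc(OCc2ccccc2)cc(OCc2ccccc2)c1C(O)/C=C/CCO[Si](C)(C)C(C)(C)C | intermediate
13 | (E)-1-[2,4-bis(benzyloxy)-6-methylphenyl]-5-(tert-butyldimethylsilyloxy)pent-2-en-1-one | Cc1cc(OCc2ccccc2)cc(OCc2ccccc2)c1C(=O)/C=C/CCO[Si](C)(C)C(C)(C)C | intermediate
14 | lithiated toluate: methyl 3,4,6-tris(benzyloxy)-2-(lithiomethyl)benzoate | COC(=O)c1c(C[Li])c(OCc2ccccc2)c(OCc2ccccc2)cc1OCc1ccccc1 | intermediate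
15 | Michael adduct lithium enolate (racemic) | COC(=O)c1c(CC(CCO[Si](C)(C)C(C)(C)C)C=C(O[Li])c2c(C)cc(OCc3ccccc3)cc2OCc2ccccc2)c(OCc2ccccc2)c(OCc2ccccc2)cc1OCc1ccccc1 | intermediate
16 | rac-2-[2,4-bis(benzyloxy)-6-methylbenzoyl]-5,6,8-tris(benzyloxy)-3-[2-(tert-butyldimethylsilyloxy)ethyl]-3,4-dihydronaphthalen-1(2H)-one (racemic, largely enolised) | O=C1C(C(=O)c2c(C)cc(OCc3ccccc3)cc2OCc2ccccc2)C(CCO[Si](C)(C)C(C)(C)C)Cc2c(OCc3ccccc3)c(OCc3ccccc3)cc(OCc3ccccc3)c12 | intermediate
17 | [2,4-bis(benzyloxy)-6-methylphenyl]{5,6,8-tris(benzyloxy)-3-[2-(tert-butyldimethylsilyloxy)ethyl]-1-hydroxynaphthalen-2-yl}methanone | Cc1cc(OCc2ccccc2)cc(OCc2ccccc2)c1C(=O)c1c(CCO[Si](C)(C)C(C)(C)C)cc2c(OCc3ccccc3)c(OCc3ccccc3)cc(OCc3ccccc3)c2c1O | intermediate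
18 | [2,4-bis(benzyloxy)-6-methylphenyl]{1,5,6,8-tetrakis(benzyloxy)-3-[2-(tert-butyldimethylsilyloxy)ethyl]naphthalen-2-yl}methanone | Cc1cc(OCc2ccccc2)cc(OCc2ccccc2)c1C(=O)c1c(CCO[Si](C)(C)C(C)(C)C)cc2c(OCc3ccccc3)c(OCc3ccccc3)cc(OCc3ccccc3)c2c1OCc1ccccc1 | intermediate
19 | [2,4-bis(benzyloxy)-6-methylphenyl][1,5,6,8-tetrakis(benzyloxy)-3-(2-hydroxyethyl)naphthalen-2-yl]methanone | Cc1cc(OCc2ccccc2)cc(OCc2ccccc2)c1C(=O)c1c(CCO)cc2c(OCc3ccccc3)c(OCc3ccccc3)cc(OCc3ccccc3)c2c1OCc1ccccc1 | intermediate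
20 | 2-{3-[2,4-bis(benzyloxy)-6-methylbenzoyl]-4,5,7,8-tetrakis(benzyloxy)naphthalen-2-yl}acetaldehyde | Cc1cc(OCc2ccccc2)cc(OCc2ccccc2)c1C(=O)c1c(CC=O)cc2c(OCc3ccccc3)c(OCc3ccccc3)cc(OCc3ccccc3)c2c1OCc1ccccc1 | intermediate
21 | 2,2,6-trimethyl-4H-1,3-dioxin-4-one | CC1=CC(=O)OC(C)(C)O1 | starting material
22 | lithium dienolate of 21 | [Li]OC1=CC(=C)OC(C)(C)O1 | intermediate
23 | [(2,2-dimethyl-6-methylidene-6H-1,3-dioxin-4-yl)oxy]trimethylsilane | C=C1C=C(O[Si](C)(C)C)OC(C)(C)O1 | intermediate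
24 | rac-6-(3-{3-[2,4-bis(benzyloxy)-6-methylbenzoyl]-4,5,7,8-tetrakis(benzyloxy)naphthalen-2-yl}-2-hydroxypropyl)-2,2-dimethyl-4H-1,3-dioxin-4-one | Cc1cc(OCc2ccccc2)cc(OCc2ccccc2)c1C(=O)c1c(CC(O)CC3=CC(=O)OC(C)(C)O3)cc2c(OCc3ccccc3)c(OCc3ccccc3)cc(OCc3ccccc3)c2c1OCc1ccccc1 | intermediate
25 | 6-(3-{3-[2,4-bis(benzyloxy)-6-methylbenzoyl]-4,5,7,8-tetrakis(benzyloxy)naphthalen-2-yl}-2-oxopropyl)-2,2-dimethyl-4H-1,3-dioxin-4-one | Cc1cc(OCc2ccccc2)cc(OCc2ccccc2)c1C(=O)c1c(CC(=O)CC3=CC(=O)OC(C)(C)O3)cc2c(OCc3ccccc3)c(OCc3ccccc3)cc(OCc3ccccc3)c2c1OCc1ccccc1 | intermediate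
26 | 6-{3-[2,4-bis(benzyloxy)-6-methylbenzoyl]-4,5,7,8-tetrakis(benzyloxy)naphthalen-2-yl}hex-1-ene-1,3,5-trione (acylketene) | Cc1cc(OCc2ccccc2)cc(OCc2ccccc2)c1C(=O)c1c(CC(=O)CC(=O)C=C=O)cc2c(OCc3ccccc3)c(OCc3ccccc3)cc(OCc3ccccc3)c2c1OCc1ccccc1 | intermediate
27 | 6-({3-[2,4-bis(benzyloxy)-6-methylbenzoyl]-4,5,7,8-tetrakis(benzyloxy)naphthalen-2-yl}methyl)-4-hydroxy-2H-pyran-2-one | Cc1cc(OCc2ccccc2)cc(OCc2ccccc2)c1C(=O)c1c(Cc3cc(O)cc(=O)o3)cc2c(OCc3ccccc3)c(OCc3ccccc3)cc(OCc3ccccc3)c2c1OCc1ccccc1 | intermediate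
28 | 6-{[3-(2,4-dihydroxy-6-methylbenzoyl)-4,5,7,8-tetrahydroxynaphthalen-2-yl]methyl}-4-hydroxy-2H-pyran-2-one | Cc1cc(O)cc(O)c1C(=O)c1c(Cc3cc(O)cc(=O)o3)cc2c(O)c(O)cc(O)c2c1O | intermediate
29 | 6-(2,4-dihydroxy-6-methylbenzoyl)-2,5-dihydroxy-7-[(4-hydroxy-2-oxo-2H-pyran-6-yl)methyl]naphthalene-1,4-dione (achiral) | Cc1cc(O)cc(O)c1C(=O)c1c(Cc2cc(O)cc(=O)o2)cc2c(c1O)C(=O)C=C(O)C2=O | target

## Step count and risk

Total step count: 18.

Longest linear sequence: 13 steps (steps 5, 6, 7, 8, 9, 10, 11, 12, 13, 15, 16, 17, 18; from 8 to 29).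

The three steps most likely to fail:

Step 9 (Michael–Dieckmann annulation). The basic toluate anion may deprotonate the enone at its gamma position or self-condense, or the Dieckmann closure may stall. The fallback sets out from 5 and comes back to the route at 17. Lithiated 5 (LiN(iPr)2, THF, −78 °C) is quenched with PhSSPh to give methyl 3,4,6-tris(benzyloxy)-2-[(phenylsulfanyl)methyl]benzoate F2. Oxidation with one equivalent of mCPBA at −78 °C gives methyl 3,4,6-tris(benzyloxy)-2-[(phenylsulfinyl)methyl]benzoate F3. The softer, sulfinyl-stabilised anion of F3 (LiN(iPr)2, THF, −78 °C) adds to enone 13 in a Hauser sulfoxide annulation and closes to the 4-(phenylsulfinyl)tetralone F4, which is not isolated. On warming, F4 loses benzenesulfenic acid by syn-elimination and tautomerises to naphthol 17, so that 16 and the DDQ step are bypassed.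

Step 15 (vinylogous Mukaiyama aldol). Arylacetaldehyde 20 carries an ortho aroyl group and may enolise and cyclise onto the ketone (benzopyrylium formation) under Lewis acid before it is intercepted. The fallback sets out from 19 and comes back at 25, replacing the aldol by a Claisen-type acylation. Alcohol 19 is oxidised directly with catalytic TEMPO and PhI(OAc)2 in MeCN/H2O to 2-{3-[2,4-bis(benzyloxy)-6-methylbenzoyl]-4,5,7,8-tetrakis(benzyloxy)naphthalen-2-yl}acetic acid F5. Carbonyldiimidazole in THF converts F5 into the acyl imidazole 1-(1H-imidazol-1-yl)-2-{3-[2,4-bis(benzyloxy)-6-methylbenzoyl]-4,5,7,8-tetrakis(benzyloxy)naphthalen-2-yl}ethan-1-one F6. Addition of F6 to two equivalents of lithium dienolate 22 at −78 °C gives keto-dioxinone 25 by C-acylation, so that 20, 23, 24 and step 16 are not needed.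

Step 2 (Teuber oxidation). The phenol of 2 is hydrogen-bonded to the ester and may react sluggishly with the nitroxyl radical. The fallback sets out from 2 and comes back at 4. In an Elbs persulfate oxidation, 2 is treated with K2S2O8 in cold aqueous NaOH; the phenolate attacks peroxydisulfate through its para carbon to give potassium 6-(benzyloxy)-4-hydroxy-3-(methoxycarbonyl)-2-methylphenyl sulfate F1 (salicylates are classical substrates, and the di-ortho-substituted ester resists saponification). Warming F1 in dilute aqueous HCl hydrolyses the sulfate ester to hydroquinone 4, which is benzylated as in the second half of step 3 to give 5.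

## Further compounds

F1 | step 2 | potassium 6-(benzyloxy)-4-hydroxy-3-(methoxycarbonyl)-2-methylphenyl sulfate | COC(=O)c1c(C)c(OS(=O)(=O)[O-])c(OCc2ccccc2)cc1O.[K+]
F2 | step 9 | methyl 3,4,6-tris(benzyloxy)-2-[(phenylsulfanyl)methyl]benzoate | COC(=O)c1c(CSc2ccccc2)c(OCc2ccccc2)c(OCc2ccccc2)cc1OCc1ccccc1
F3 | step 9 | methyl 3,4,6-tris(benzyloxy)-2-[(phenylsulfinyl)methyl]benzoate (racemic at sulfur) | COC(=O)c1c(CS(=O)c2ccccc2)c(OCc2ccccc2)c(OCc2ccccc2)cc1OCc1ccccc1
F4 | step 9 | 2-[2,4-bis(benzyloxy)-6-methylbenzoyl]-5,6,8-tris(benzyloxy)-3-[2-(tert-butyldimethylsilyloxy)ethyl]-4-(phenylsulfinyl)-3,4-dihydronaphthalen-1(2H)-one (diastereomer mixture, racemic) | O=C1C(C(=O)c2c(C)cc(OCc3ccccc3)cc2OCc2ccccc2)C(CCO[Si](C)(C)C(C)(C)C)C(S(=O)c2ccccc2)c2c(OCc3ccccc3)c(OCc3ccccc3)cc(OCc3ccccc3)c12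
F5 | step 15 | 2-{3-[2,4-bis(benzyloxy)-6-methylbenzoyl]-4,5,7,8-tetrakis(benzyloxy)naphthalen-2-yl}acetic acid | Cc1cc(OCc2ccccc2)cc(OCc2ccccc2)c1C(=O)c1c(CC(=O)O)cc2c(OCc3ccccc3)c(OCc3ccccc3)cc(OCc3ccccc3)c2c1OCc1ccccc1
F6 | step 15 | 1-(1H-imidazol-1-yl)-2-{3-[2,4-bis(benzyloxy)-6-methylbenzoyl]-4,5,7,8-tetrakis(benzyloxy)naphthalen-2-yl}ethan-1-one | Cc1cc(OCc2ccccc2)cc(OCc2ccccc2)c1C(=O)c1c(CC(=O)n3ccnc3)cc2c(OCc3ccccc3)c(OCc3ccccc3)cc(OCc3ccccc3)c2c1OCc1ccccc1
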